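**Plan**
- Ring A is cut at C8–C8a and C4a–C5 (flavanone numbering). Its 5-OH/7-OMe pattern, with the OH peri to the C4 carbonyl and the ring fused to ring C at C4a–C8a, is what a 1,3-dimethoxy-1-silyloxy diene delivers onto the C5=C6 bond of a 2-aryl-2,3-dihydropyran-4-one.
- The dienophile carries a phenylsulfinyl group at C5. It activates the enone and leaves by thermal syn elimination, whereas a sulfonyl group or halogen there would need base, which opens ring C.
- Ring C is cut at O1–C6 and C2–C3 (hetero-Diels–Alder of an aryl aldehyde with Danishefsky's diene). The aryl–geranyl bond is cut last, back to veratraldehyde and geranyl bromide.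
- Forward order: geranyl chain onto the arene, ring C, C5 functionalisation (I, then SPh, then S(O)Ph), ring A in the last step.
- Stereochemistry: C2 (S) is set in the BINOL–titanium hetero-Diels–Alder step and is not touched again; the E-alkene comes in with geranyl bromide.

Key step: step 8

Assumption: (S)-BINOL/Ti(OiPr)4 is taken to direct C–C bond formation to the Si face of the aryl aldehyde, the sense known for its allylation and aldol reactions, which gives 2S; the antipodal ligand would serve if the sense were reversed.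

Step 1
Reactants: 1 veratraldehyde (3,4-dimethoxybenzaldehyde); 2 geranyl bromide
Product: 6 2-geranyl-3,4-dimethoxybenzaldehyde, via lithium amino alkoxide 3 (not isolated), via C2-lithiated amino alkoxide 4 (not isolated), via geranylated amino alkoxide 5 (not isolated)
Conditions: LiN(Me)CH2CH2NMe2 (from Me2NCH2CH2NHMe and n-BuLi), THF, −20 °C; n-BuLi, −20 °C; CuBr·SMe2 (cat.), 2, −78 → 0 °C; then H2O
Reagents that add atoms: none
Why: The α-amino alkoxide masks the aldehyde and, together with the 3-methoxy group, directs lithiation to C2 (Comins-type directed ortho-metalation), and copper-catalysed SN2 allylation of the aryllithium by geranyl bromide keeps the E-alkene before aqueous work-up returns the aldehyde.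

Step 2
Reactants: 6 2-geranyl-3,4-dimethoxybenzaldehyde; 7 Danishefsky's diene ((E)-1-methoxy-3-(trimethylsilyloxy)buta-1,3-diene)
Product: 9 (2S)-2-(2-geranyl-3,4-dimethoxyphenyl)-2,3-dihydro-4H-pyran-4-one, via silylated aldol adduct 8 (not isolated)
Conditions: (S)-BINOL/Ti(OiPr)4 (10 mol%), 4 Å MS, Et2O, −20 °C; then TFA (cat.), CH2Cl2, 0 °C
Reagents that add atoms: none
Why: This is a Keck-type catalytic asymmetric hetero-Diels–Alder reaction that runs through a Mukaiyama aldol adduct and closes to the dihydropyranone on brief acid treatment, with the BINOL–titanium complex exposing the Si face of the bound aldehyde so that C2 is formed as S.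

Step 3
Reactants: 9 (2S)-2-(2-geranyl-3,4-dimethoxyphenyl)-2,3-dihydro-4H-pyran-4-one
Product: 10 (2S)-2-(2-geranyl-3,4-dimethoxyphenyl)-5-iodo-2,3-dihydro-4H-pyran-4-one
Conditions: I2, pyridine, CH2Cl2, 0 °C → rt; aq Na2S2O3 work-up
Reagents that add atoms: iodine, II
Why: The vinylogous ester is nucleophilic at C5, so iodine/pyridine should effect the usual α-iodination of a β-alkoxy enone (Johnson-type) by electrophilic attack and proton loss, under conditions too mild to touch the veratrole ring, the isolated alkenes or C2.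

Step 4
Reactants: 10 (2S)-2-(2-geranyl-3,4-dimethoxyphenyl)-5-iodo-2,3-dihydro-4H-pyran-4-one
Product: 11 (2S)-2-(2-geranyl-3,4-dimethoxyphenyl)-5-(phenylsulfanyl)-2,3-dihydro-4H-pyran-4-one
Conditions: PhSH, Pd2(dba)3 (cat.), Xantphos, i-Pr2NEt, 1,4-dioxane, 60 °C
Reagents that add atoms: thiophenol, Sc1ccccc1
Why: Palladium-catalysed C–S cross-coupling (Migita-type thiolation) of the reactive α-iodoenone should proceed by oxidative addition, thiolate exchange and reductive elimination with only a hindered tertiary amine as base, which leaves the C3 protons and therefore C2 alone.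

Step 5
Reactants: 11 (2S)-2-(2-geranyl-3,4-dimethoxyphenyl)-5-(phenylsulfanyl)-2,3-dihydro-4H-pyran-4-one
Product: 12 (2S)-2-(2-geranyl-3,4-dimethoxyphenyl)-5-(phenylsulfinyl)-2,3-dihydro-4H-pyran-4-one (both epimers at sulfur, used together)
Conditions: mCPBA (1.0 equiv), CH2Cl2, −78 °C; aq NaHCO3/Na2S2O3
Reagents that add atoms: 3-chloroperbenzoic acid (mCPBA), OOC(=O)c1cccc(Cl)c1
Why: Peracid oxidation of a thioether to the sulfoxide is far faster at −78 °C than epoxidation of trisubstituted alkenes or further oxidation to the sulfone, and the uncontrolled sulfur stereocentre is irrelevant because sulfur is expelled in step 8.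

Step 6
Reactants: 13 methyl acetoacetate
Product: 14 methyl (E)-3-methoxybut-2-enoate
Conditions: HC(OMe)3, H2SO4 (cat.), MeOH, rt; distillation
Reagents that add atoms: trimethyl orthoformate, COC(OC)OC
Why: Acid-catalysed ketalisation of the ketone by the orthoformate followed by loss of methanol gives the conjugated E enol ether, the standard O-methylation of a β-keto ester.

Step 7
Reactants: 14 methyl (E)-3-methoxybut-2-enoate
Product: 16 (1E)-1,3-dimethoxy-1-(trimethylsilyloxy)buta-1,3-diene (Brassard diene; the ketene acetal geometry is immaterial), via lithium dienolate 15 (not isolated)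
Conditions: LiN(i-Pr)2, THF, −78 °C; Me3SiCl, −78 °C → rt; distillation
Reagents that add atoms: chlorotrimethylsilane, C[Si](C)(C)Cl
Why: Kinetic γ-deprotonation of the β-methoxy enoate gives the extended dienolate, which is silylated on oxygen, the standard preparation of 1,3-dialkoxy-1-silyloxy dienes.

Step 8
Reactants: 12 (2S)-2-(2-geranyl-3,4-dimethoxyphenyl)-5-(phenylsulfinyl)-2,3-dihydro-4H-pyran-4-one; 16 (1E)-1,3-dimethoxy-1-(trimethylsilyloxy)buta-1,3-diene
Product: 19 (2S)-2-(2-geranyl-3,4-dimethoxyphenyl)-5-hydroxy-7-methoxychroman-4-one, via sulfinyl cycloadduct 17 (not isolated), via silyl ketal enone 18 (not isolated)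
Conditions: 16 (3 equiv), toluene, 80 °C; then 0.5 M HCl, THF, 0 °C
Reagents that add atoms: none
Why: Proposed new method: the CH2 terminus of the diene should attack C6 of 12 (β to both C=O and S=O, the future C8a) while the ketene acetal carbon bonds to C5 (the future C4a), either in an asynchronous normal-demand [4+2] cycloaddition or by Mukaiyama–Michael addition followed by 6-(enolexo)-exo-trig closure onto the ester-type carbon, so ring A is closed by a two-bond [4+2] annulation across the C5=C6 edge. In adduct 17 the sulfinyl group and the C8a hydrogen are necessarily cis, so thermal syn elimination of benzenesulfenic acid should give 18 without base, and collapse of the C5 silyl methyl ketal on mild acid work-up followed by tautomerisation leaves OH at C5 and OMe at C7. The closest known reactions are the Diels–Alder/sulfoxide-elimination aromatisations of sulfinylquinones and 2-sulfinyl cycloalkenones with siloxy dienes, the Brassard-diene annulation of haloquinones and the cycloadditions of chromones bearing an electron-withdrawing group at C3; a monocyclic 2,3-dihydropyran-4-one has not been used in this way. No stereocentre that is formed survives, since C4a, C5 and C8a all become sp2, and C2 lies outside the reacting atoms. The step needs this regiochemistry, which the matched polarisation of the sulfinyl enone and the ketene acetal secures, chemoselectivity for the only electron-poor alkene over the geranyl double bonds, and neutral conditions, which keep ring C from opening by retro-oxa-Michael reaction and so preserve C2.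

**Compound list**
1 | veratraldehyde (3,4-dimethoxybenzaldehyde) | COc1ccc(C=O)cc1OC | starting material
2 | geranyl bromide ((2E)-1-bromo-3,7-dimethylocta-2,6-diene) | BrC/C=C(\C)CCC=C(C)C | starting material
3 | lithium (3,4-dimethoxyphenyl){[2-(dimethylamino)ethyl](methyl)amino}methanolate | [Li+].[O-]C(N(C)CCN(C)C)c1ccc(OC)c(OC)c1 | intermediate
4 | C2-lithiated derivative of 3 (aryllithium, lithium alkoxide) | [Li+].[O-]C(N(C)CCN(C)C)c1ccc(OC)c(OC)c1[Li] | intermediate
5 | lithium (2-geranyl-3,4-dimethoxyphenyl){[2-(dimethylamino)ethyl](methyl)amino}methanolate | [Li+].[O-]C(N(C)CCN(C)C)c1ccc(OC)c(OC)c1C/C=C(\C)CCC=C(C)C | intermediate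
6 | 2-[(2E)-3,7-dimethylocta-2,6-dien-1-yl]-3,4-dimethoxybenzaldehyde | O=Cc1ccc(OC)c(OC)c1C/C=C(\C)CCC=C(C)C | intermediate
7 | Danishefsky's diene, (E)-1-methoxy-3-(trimethylsilyloxy)buta-1,3-diene | CO/C=C/C(=C)O[Si](C)(C)C | starting material
8 | (1E,5S)-5-(2-geranyl-3,4-dimethoxyphenyl)-1-methoxy-5-(trimethylsilyloxy)pent-1-en-3-one | CO/C=C/C(=O)C[C@H](O[Si](C)(C)C)c1ccc(OC)c(OC)c1C/C=C(\C)CCC=C(C)C | intermediate
9 | (2S)-2-(2-geranyl-3,4-dimethoxyphenyl)-2,3-dihydro-4H-pyran-4-one | O=C1C=CO[C@H](c2ccc(OC)c(OC)c2C/C=C(\C)CCC=C(C)C)C1 | intermediate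
10 | (2S)-2-(2-geranyl-3,4-dimethoxyphenyl)-5-iodo-2,3-dihydro-4H-pyran-4-one | O=C1C(I)=CO[C@H](c2ccc(OC)c(OC)c2C/C=C(\C)CCC=C(C)C)C1 | intermediate
11 | (2S)-2-(2-geranyl-3,4-dimethoxyphenyl)-5-(phenylsulfanyl)-2,3-dihydro-4H-pyran-4-one | O=C1C(Sc2ccccc2)=CO[C@H](c2ccc(OC)c(OC)c2C/C=C(\C)CCC=C(C)C)C1 | intermediate
12 | (2S)-2-(2-geranyl-3,4-dimethoxyphenyl)-5-(phenylsulfinyl)-2,3-dihydro-4H-pyran-4-one, both epimers at sulfur | O=C1C(S(=O)c2ccccc2)=CO[C@H](c2ccc(OC)c(OC)c2C/C=C(\C)CCC=C(C)C)C1 | intermediate
13 | methyl acetoacetate | COC(=O)CC(C)=O | starting material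
14 | methyl (E)-3-methoxybut-2-enoate | CO/C(C)=C/C(=O)OC | intermediate
15 | lithium (1Z)-1,3-dimethoxybuta-1,3-dien-1-olate | [Li+].C=C(OC)/C=C(\OC)[O-] | intermediate
16 | (1E)-1,3-dimethoxy-1-(trimethylsilyloxy)buta-1,3-diene | C=C(OC)/C=C(\OC)O[Si](C)(C)C | intermediate
17 | (2S)-2-(2-geranyl-3,4-dimethoxyphenyl)-5,7-dimethoxy-4a-(phenylsulfinyl)-5-(trimethylsilyloxy)-2,3,4a,5,8,8a-hexahydro-4H-chromen-4-one, cis-fused, diastereomer mixture at C4a, C5, C8a and sulfur | COC1=CC(OC)(O[Si](C)(C)C)C2(S(=O)c3ccccc3)C(=O)C[C@@H](c3ccc(OC)c(OC)c3C/C=C(\C)CCC=C(C)C)OC2C1 | intermediate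
18 | (2S)-2-(2-geranyl-3,4-dimethoxyphenyl)-5,7-dimethoxy-5-(trimethylsilyloxy)-2,3,5,8-tetrahydro-4H-chromen-4-one, both epimers at C5 | COC1=CC(OC)(O[Si](C)(C)C)C2=C(C1)O[C@H](c3ccc(OC)c(OC)c3C/C=C(\C)CCC=C(C)C)CC2=O | intermediate
19 | (2S)-2-{2-[(2E)-3,7-dimethylocta-2,6-dien-1-yl]-3,4-dimethoxyphenyl}-5-hydroxy-7-methoxychroman-4-one | COc1cc(O)c2c(c1)O[C@H](c1ccc(OC)c(OC)c1C/C=C(\C)CCC=C(C)C)CC2=O | target

**Step count:** 8 steps in total. The longest linear sequence is 6 steps (steps 1, 2, 3, 4, 5, 8); steps 6 and 7 make the diene in a side branch.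

**Steps most likely to fail**

Step 8 (the step carrying the label). The push–pull C5=C6 bond may react too slowly for the thermally fragile diene. Alternatively, a stepwise Michael addition may be followed by β-elimination of the ring oxygen instead of ring closure, which opens ring C and erodes C2. The fallback uses known chemistry, brings ring A in as a preformed arene, sets out from aldehyde 6 and comes back at 19. Claisen–Schmidt condensation of 6 with commercial 2'-hydroxy-4',6'-dimethoxyacetophenone (KOH, EtOH, rt) would give the chalcone (2E)-3-(2-geranyl-3,4-dimethoxyphenyl)-1-(2-hydroxy-4,6-dimethoxyphenyl)prop-2-en-1-one F1. Oxa-Michael ring closure (NaOAc, EtOH, reflux) would give racemic 2-(2-geranyl-3,4-dimethoxyphenyl)-5,7-dimethoxychroman-4-one F2. Chelation-controlled cleavage of the methyl ether peri to the carbonyl (MgI2·OEt2, THF, 50 °C) would give racemic 2-(2-geranyl-3,4-dimethoxyphenyl)-5-hydroxy-7-methoxychroman-4-one F3. Separation on a polysaccharide chiral stationary phase would then deliver 19 beside the (2R)-enantiomer F4, which can be returned to the racemate through base-mediated chalcone equilibration.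

Step 1. Metalation may occur at C5 or C6 instead of C2 or stay incomplete, and the allylation may take the SN2′ course to the linalyl isomer. The fallback replaces directed metalation by halogen–metal exchange at a fixed position, sets out from geranyl bromide 2 together with commercial 2-bromo-3,4-dimethoxybenzaldehyde, and comes back at 6. The bromo aldehyde would be protected (HC(OMe)3, TsOH cat., MeOH) as 2-bromo-1-(dimethoxymethyl)-3,4-dimethoxybenzene F5. Bromine–lithium exchange (n-BuLi, THF, −78 °C) would give [6-(dimethoxymethyl)-2,3-dimethoxyphenyl]lithium F6. Coupling with 2 under CuBr·SMe2 catalysis would give 1-(dimethoxymethyl)-2-geranyl-3,4-dimethoxybenzene F7, and brief treatment with 1 M HCl in THF would release 6.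

Step 4. Conjugate addition of thiolate at C6 with opening of ring C, reductive loss of iodine, or poisoning of the catalyst by thiolate may outrun the cross-coupling. The fallback builds the sulfinyl pyranone from an acyclic precursor, sets out from aldehyde 6 and comes back at sulfoxide 12, bypassing steps 2 to 5.
- Mukaiyama aldol addition of 1-(tert-butylsulfanyl)-1-(trimethylsilyloxy)ethene to 6 under the same (S)-BINOL/Ti(OiPr)4 catalyst would give S-tert-butyl (3S)-3-(2-geranyl-3,4-dimethoxyphenyl)-3-(trimethylsilyloxy)propanethioate F8.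
- Acidic work-up would desilylate it to S-tert-butyl (3S)-3-(2-geranyl-3,4-dimethoxyphenyl)-3-hydroxypropanethioate F9.
- Acylation of excess LiCH2S(O)Ph (from methyl phenyl sulfoxide and LiN(i-Pr)2, THF, −78 °C) would give (4S)-4-(2-geranyl-3,4-dimethoxyphenyl)-4-hydroxy-1-(phenylsulfinyl)butan-2-one F10.
- Condensation with Me2NCH(OMe)2 (toluene, rt → 60 °C) at the activated methylene, followed by addition–elimination ring closure of the hydroxyl group, would give 12.

**Further compounds**
F1 | step 8 | (2E)-3-(2-geranyl-3,4-dimethoxyphenyl)-1-(2-hydroxy-4,6-dimethoxyphenyl)prop-2-en-1-one | COc1cc(O)c(C(=O)/C=C/c2ccc(OC)c(OC)c2C/C=C(\C)CCC=C(C)C)c(OC)c1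
F2 | step 8 | racemic 2-(2-geranyl-3,4-dimethoxyphenyl)-5,7-dimethoxychroman-4-one | COc1cc(OC)c2c(c1)OC(c1ccc(OC)c(OC)c1C/C=C(\C)CCC=C(C)C)CC2=O
F3 | step 8 | racemic 2-(2-geranyl-3,4-dimethoxyphenyl)-5-hydroxy-7-methoxychroman-4-one | COc1cc(O)c2c(c1)OC(c1ccc(OC)c(OC)c1C/C=C(\C)CCC=C(C)C)CC2=O
F4 | step 8 | (2R)-2-(2-geranyl-3,4-dimethoxyphenyl)-5-hydroxy-7-methoxychroman-4-one | COc1cc(O)c2c(c1)O[C@@H](c1ccc(OC)c(OC)c1C/C=C(\C)CCC=C(C)C)CC2=O
F5 | step 1 | 2-bromo-1-(dimethoxymethyl)-3,4-dimethoxybenzene | COC(OC)c1ccc(OC)c(OC)c1Br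
F6 | step 1 | [6-(dimethoxymethyl)-2,3-dimethoxyphenyl]lithium | [Li]c1c(C(OC)OC)ccc(OC)c1OC
F7 | step 1 | 1-(dimethoxymethyl)-2-geranyl-3,4-dimethoxybenzene | COC(OC)c1ccc(OC)c(OC)c1C/C=C(\C)CCC=C(C)C
F8 | step 4 | S-tert-butyl (3S)-3-(2-geranyl-3,4-dimethoxyphenyl)-3-(trimethylsilyloxy)propanethioate | CC(C)(C)SC(=O)C[C@H](O[Si](C)(C)C)c1ccc(OC)c(OC)c1C/C=C(\C)CCC=C(C)C
F9 | step 4 | S-tert-butyl (3S)-3-(2-geranyl-3,4-dimethoxyphenyl)-3-hydroxypropanethioate | CC(C)(C)SC(=O)C[C@H](O)c1ccc(OC)c(OC)c1C/C=C(\C)CCC=C(C)C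
F10 | step 4 | (4S)-4-(2-geranyl-3,4-dimethoxyphenyl)-4-hydroxy-1-(phenylsulfinyl)butan-2-one, both epimers at sulfur | O=C(CS(=O)c1ccccc1)C[C@H](O)c1ccc(OC)c(OC)c1C/C=C(\C)CCC=C(C)C
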